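The route rests on making the C8–C7 bond and the C4a=C8a double bond of the 5,6,7,8-tetrahydro-1H-isochromen-8-one core in one pot. An aldehyde tethered to the C6 oxygen hydroacylates the C6 vinyl group; this closes a temporary oxan-4-one, forges C8–C7 and sets C7. A phosphine then opens that ring, the released vinyl ketone cyclises onto a β-methoxy enone (C8a to C4a), and oxa-6π closure forms the pyran ring. The step exploits that C8 lies β to both oxygens: O–C6 through C7, and O2 through C8a–C1. Its precursor is an open-chain 3-oxopropyl ether of a chiral hex-1-en-3-ol derivative; the orsellinate is attached last.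

Key step: step 8

Remark: positions are numbered as in 1H-isochromene (C1, O2, C3, C4, C4a, C5–C8, C8a); the target is (6R,7R), with the C6 ester and the C7 methyl cis.

Step 1
Reactants: 1 (R)-epichlorohydrin; 2 trimethylsilylacetylene
Product: 3 (2R)-1-chloro-5-(trimethylsilyl)pent-4-yn-2-ol
Conditions: 2, n-BuLi, THF, −78 °C; BF3·OEt2; then 1, −78 °C; aq. NH4Cl
Reagents that add atoms: none
Why: BF3-promoted opening of the epoxide by the lithium acetylide at the unsubstituted carbon (Yamaguchi conditions) should give the chlorohydrin, and the stereocentre of 1 is not touched.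

Step 2
Reactants: 3
Product: 6 (3R)-hex-1-en-5-yn-3-ol, via alkynyl epoxide 4 (not isolated), via silyl enynol 5 (not isolated)
Conditions: Me3S+ I− (3.5 equiv), n-BuLi (3.5 equiv), THF, −10 → 23 °C; then K2CO3 (cat.), MeOH, 23 °C
Reagents that add atoms: trimethylsulfonium iodide, C[S+](C)C.[I-]
Why: Base closes the chlorohydrin to the epoxide, dimethylsulfonium methylide opens it at CH2 and the betaine loses Me2S (one-carbon homologation of an epoxide to an allylic alcohol), and methanolysis then removes the C-silyl group, all without involving the carbinol centre.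

Step 3
Reactants: 6 (3R)-hex-1-en-5-yn-3-ol; 7 (3-bromopropoxy)(tert-butyl)dimethylsilane
Product: 8 tert-butyl{3-[(3R)-hex-1-en-5-yn-3-yloxy]propoxy}dimethylsilane
Conditions: NaH (1.1 equiv), n-Bu4NI (cat.), DMF, 0 → 23 °C
Reagents that add atoms: none
Why: Williamson etherification of the sodium alkoxide with the primary bromide (iodide catalysis) should install the three-carbon tether on the C6 oxygen with retention.

Step 4
Reactants: 9 4-tert-butoxy-4-oxobutanoic acid
Product: 11 tert-butyl 4-[methoxy(methyl)amino]-4-oxobutanoate, via acyl imidazole 10 (not isolated)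
Conditions: CDI, CH2Cl2, 23 °C; then MeNH(OMe)·HCl
Reagents that add atoms: N,O-dimethylhydroxylamine hydrochloride, CNOC.Cl
Why: Amide coupling through the acyl imidazole should give the Weinreb amide; no stereocentre is present.

Step 5
Reactants: 8 tert-butyl{3-[(3R)-hex-1-en-5-yn-3-yloxy]propoxy}dimethylsilane; 11 tert-butyl 4-[methoxy(methyl)amino]-4-oxobutanoate
Product: 13 tert-butyl (5E,8R)-8-[3-(tert-butyldimethylsilyloxy)propoxy]-6-methoxy-4-oxodeca-5,9-dienoate, via ynone 12 (not isolated)
Conditions: 8, n-BuLi, THF, −78 °C; 11, −78 → −20 °C; aq. NH4Cl, extraction; then MeOH, PBu3 (10 mol %), 23 °C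
Reagents that add atoms: methanol, CO
Why: Weinreb ketone synthesis with the lithium acetylide should give the ynone, and phosphine-catalysed conjugate addition of methanol masks it as the β-methoxy enone, which should be inert to Rh–H yet remains a vinylogous acylating carbon for step 8.

Step 6
Reactants: 13
Product: 14 tert-butyl (5E,8R)-8-(3-hydroxypropoxy)-6-methoxy-4-oxodeca-5,9-dienoate
Conditions: TBAF (1.2 equiv), AcOH (1.2 equiv), THF, 0 → 23 °C
Reagents that add atoms: none
Why: Buffered fluoride desilylation should free the primary alcohol and leave the enol ether and the tert-butyl ester intact.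

Step 7
Reactants: 14
Product: 15 tert-butyl (5E,8R)-6-methoxy-4-oxo-8-(3-oxopropoxy)deca-5,9-dienoate
Conditions: Dess–Martin periodinane, CH2Cl2, 0 → 23 °C
Reagents that add atoms: none
Why: Dess–Martin oxidation under non-basic conditions should give the β-alkoxy aldehyde without retro-oxa-Michael loss of acrolein.

Step 8
Reactants: 15
Product: 19 tert-butyl 3-[(6R,7R)-6-hydroxy-7-methyl-8-oxo-5,6,7,8-tetrahydro-1H-isochromen-3-yl]propanoate, via oxanone 16 (not isolated), via hydroxy dienone 17 (not isolated), via trienone 18 (not isolated)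
Conditions: [Rh(cod)2]BF4/dcpe (5 mol %), 1,2-dichloroethane, 40 °C; then PBu3 (0.3 equiv), DBU (0.1 equiv), t-AmOH, 23 °C, same flask; AcOH quench
Reagents that add atoms: none
Why: Proposed new method: Rh(I) adds oxidatively to the aldehyde C–H of 15 (held by the ether oxygen in a five-membered chelate), the Rh–H adds across the vinyl group in the branched sense and reductive elimination closes the temporary oxan-4-one 16 in a 6-exo mode, which makes C8–C7. PBu3/DBU then opens 16 by retro-oxa-Michael elimination at the C8a methylene to vinyl ketone 17, the phosphonium enolate formed from it attacks C4a of the β-methoxy enone (6-(enolendo)-exo-trig addition–elimination with loss of methanol, closing the carbocycle), and loss of PBu3 leaves the 2-methylidene dienone 18, whose 1-oxatriene closes by thermal disrotatory oxa-6π electrocyclisation to the 2H-pyran ring, so that the new C4a–C8a bond becomes the ring-fusion double bond. The closest known reactions are heteroatom-directed Rh-catalysed intramolecular hydroacylation of allyl ethers to α-methyl ketones, the phosphine-catalysed intramolecular Rauhut–Currier reaction and the dienone-to-2H-pyran valence isomerisation; their union in one flask and the vinylogous-ester acceptor are untested. C7 is the only new stereocentre: it is set in the hydroacylation by the C6 centre, with the methyl group and the C6 side chain both equatorial in the chair-like insertion step, giving the 2,3-trans oxanone, which is also the more stable epimer at this enolisable carbon and which maps onto the 6,7-cis (6R,7R) arrangement once C5 replaces the oxygen as ring member. The step needs branched instead of linear insertion (six- against seven-membered ring, O-chelate), ring opening on the methylene side and not at C7 (less hindered, kinetically more acidic protons) and bonding of C8a to C4a (the only six-membered closure, and the phosphine adds to the vinyl ketone, not to the β-methoxy enone). The basic phase is kept short, run in t-AmOH and quenched with AcOH, because 19 can lose water toward the phenol.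

Step 9
Reactants: 20 orsellinic acid
Product: 22 2,4-bis(methoxymethoxy)-6-methylbenzoic acid, via MOM ester 21 (not isolated)
Conditions: NaH (3.5 equiv), MOMCl (3.5 equiv), DMF, 0 → 23 °C; then LiOH, THF/H2O, 40 °C; 1 M HCl to pH 4, 0 °C
Reagents that add atoms: chloromethyl methyl ether, COCCl
Why: Exhaustive O-alkylation followed by saponification of the labile methoxymethyl ester should give the acid with both phenols protected as acetals.

Step 10
Reactants: 19 tert-butyl 3-[(6R,7R)-6-hydroxy-7-methyl-8-oxo-5,6,7,8-tetrahydro-1H-isochromen-3-yl]propanoate; 22 2,4-bis(methoxymethoxy)-6-methylbenzoic acid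
Product: 24 (6R,7R)-3-(3-tert-butoxy-3-oxopropyl)-7-methyl-8-oxo-5,6,7,8-tetrahydro-1H-isochromen-6-yl 2,4-bis(methoxymethoxy)-6-methylbenzoate, via acid chloride 23 (not isolated)
Conditions: 22, 1-chloro-N,N,2-trimethylprop-1-en-1-amine (Ghosez's reagent), CH2Cl2, 0 °C; then 19, pyridine, DMAP (cat.), 0 → 23 °C
Reagents that add atoms: none
Why: Acid chloride formation under neutral conditions and DMAP-catalysed acylation with pyridine as the only base should esterify the C6 hydroxyl with retention at C6 and without enolising C7.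

Step 11
Reactants: 24
Product: 25 3-[(6R,7R)-6-(2,4-dihydroxy-6-methylbenzoyloxy)-7-methyl-8-oxo-5,6,7,8-tetrahydro-1H-isochromen-3-yl]propanoic acid (target)
Conditions: TFA/CH2Cl2 (1:4), 0 → 23 °C; evaporation with toluene
Reagents that add atoms: none
Why: Acidolysis should cleave the tert-butyl ester (as isobutene) and both methoxymethyl ethers in one operation, with C6 and C7 unchanged.

Compound list
1 | (R)-epichlorohydrin, (2R)-2-(chloromethyl)oxirane | ClC[C@H]1CO1 | starting material
2 | trimethylsilylacetylene | C#C[Si](C)(C)C | starting material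
3 | (2R)-1-chloro-5-(trimethylsilyl)pent-4-yn-2-ol | ClC[C@H](O)CC#C[Si](C)(C)C | intermediate
4 | trimethyl{3-[(2R)-oxiran-2-yl]prop-1-yn-1-yl}silane | C1[C@H](O1)CC#C[Si](C)(C)C | intermediate (not isolated)
5 | (3R)-6-(trimethylsilyl)hex-1-en-5-yn-3-ol | C=C[C@H](O)CC#C[Si](C)(C)C | intermediate (not isolated)
6 | (3R)-hex-1-en-5-yn-3-ol | C=C[C@H](O)CC#C | intermediate
7 | (3-bromopropoxy)(tert-butyl)dimethylsilane | BrCCCO[Si](C)(C)C(C)(C)C | starting material
8 | tert-butyl{3-[(3R)-hex-1-en-5-yn-3-yloxy]propoxy}dimethylsilane | C=C[C@H](OCCCO[Si](C)(C)C(C)(C)C)CC#C | intermediate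
9 | 4-tert-butoxy-4-oxobutanoic acid (mono-tert-butyl succinate) | CC(C)(C)OC(=O)CCC(=O)O | starting material
10 | tert-butyl 4-(1H-imidazol-1-yl)-4-oxobutanoate | CC(C)(C)OC(=O)CCC(=O)n1ccnc1 | intermediate (not isolated)
11 | tert-butyl 4-[methoxy(methyl)amino]-4-oxobutanoate | CC(C)(C)OC(=O)CCC(=O)N(C)OC | intermediate
12 | tert-butyl (8R)-8-[3-(tert-butyldimethylsilyloxy)propoxy]-4-oxodec-9-en-5-ynoate | C=C[C@H](OCCCO[Si](C)(C)C(C)(C)C)CC#CC(=O)CCC(=O)OC(C)(C)C | intermediate (not isolated)
13 | tert-butyl (5E,8R)-8-[3-(tert-butyldimethylsilyloxy)propoxy]-6-methoxy-4-oxodeca-5,9-dienoate | C=C[C@H](OCCCO[Si](C)(C)C(C)(C)C)C/C(OC)=C\C(=O)CCC(=O)OC(C)(C)C | intermediate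
14 | tert-butyl (5E,8R)-8-(3-hydroxypropoxy)-6-methoxy-4-oxodeca-5,9-dienoate | C=C[C@H](OCCCO)C/C(OC)=C\C(=O)CCC(=O)OC(C)(C)C | intermediate
15 | tert-butyl (5E,8R)-6-methoxy-4-oxo-8-(3-oxopropoxy)deca-5,9-dienoate | C=C[C@H](OCCC=O)C/C(OC)=C\C(=O)CCC(=O)OC(C)(C)C | intermediate
16 | tert-butyl (5E)-6-methoxy-7-[(2R,3R)-3-methyl-4-oxooxan-2-yl]-4-oxohept-5-enoate | O1CCC(=O)[C@H](C)[C@H]1C/C(OC)=C\C(=O)CCC(=O)OC(C)(C)C | intermediate (not isolated)
17 | tert-butyl (5E,8R,9R)-8-hydroxy-6-methoxy-9-methyl-4,10-dioxododeca-5,11-dienoate | C=CC(=O)[C@H](C)[C@H](O)C/C(OC)=C\C(=O)CCC(=O)OC(C)(C)C | intermediate (not isolated)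
18 | tert-butyl (5Z)-5-[(4R,5R)-5-hydroxy-4-methyl-2-methylidene-3-oxocyclohexylidene]-4-oxopentanoate | C=C1C(=O)[C@H](C)[C@H](O)C/C1=C/C(=O)CCC(=O)OC(C)(C)C | intermediate (not isolated)
19 | tert-butyl 3-[(6R,7R)-6-hydroxy-7-methyl-8-oxo-5,6,7,8-tetrahydro-1H-isochromen-3-yl]propanoate | O[C@@H]1CC2=C(COC(CCC(=O)OC(C)(C)C)=C2)C(=O)[C@@H]1C | intermediate
20 | orsellinic acid (2,4-dihydroxy-6-methylbenzoic acid) | Cc1cc(O)cc(O)c1C(=O)O | starting material
21 | methoxymethyl 2,4-bis(methoxymethoxy)-6-methylbenzoate | Cc1cc(OCOC)cc(OCOC)c1C(=O)OCOC | intermediate (not isolated)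
22 | 2,4-bis(methoxymethoxy)-6-methylbenzoic acid | Cc1cc(OCOC)cc(OCOC)c1C(=O)O | intermediate
23 | 2,4-bis(methoxymethoxy)-6-methylbenzoyl chloride | Cc1cc(OCOC)cc(OCOC)c1C(=O)Cl | intermediate (not isolated)
24 | (6R,7R)-3-(3-tert-butoxy-3-oxopropyl)-7-methyl-8-oxo-5,6,7,8-tetrahydro-1H-isochromen-6-yl 2,4-bis(methoxymethoxy)-6-methylbenzoate | Cc1cc(OCOC)cc(OCOC)c1C(=O)O[C@@H]1CC2=C(COC(CCC(=O)OC(C)(C)C)=C2)C(=O)[C@@H]1C | intermediate
25 | 3-[(6R,7R)-6-(2,4-dihydroxy-6-methylbenzoyloxy)-7-methyl-8-oxo-5,6,7,8-tetrahydro-1H-isochromen-3-yl]propanoic acid | Cc1cc(O)cc(O)c1C(=O)O[C@@H]1CC2=C(COC(CCC(=O)O)=C2)C(=O)[C@@H]1C | target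

Total step count: 11. Longest linear sequence: 9 steps (1, 2, 3, 5, 6, 7, 8, 10, 11).

Steps most likely to fail

Step 8 (proposed new method). The ways it could go wrong:
- the acyl rhodium hydride may insert in the linear sense and close the seven-membered oxepanone, or decarbonylate;
- the base may open the oxanone on the C7 side, which erases the C6 configuration on re-closure, or deprotonate C5 and expel the C6 oxygen;
- the product may dehydrate toward the aromatic phenol.

The fallback runs the same bond set with established single reactions; it sets out from 15 and returns at 19. Aldehyde 15 would be cyclised to the oxanone 16 by thiol-catalysed radical-chain hydroacylation (tert-dodecanethiol, radical initiator, 60 °C; acyl-radical 6-exo cyclisation of the citronellal-to-menthone type) and isolated. Kinetic deprotonation of the methylene of 16 with LiHMDS at −78 °C, β-elimination on warming and capture of the C6 alkoxide with TBSCl would give the ring-opened silyl ether F1. PMe3 in t-AmOH would then effect the Rauhut–Currier closure and oxa-6π ring closure to the bicyclic silyl ether F2, and HF·pyridine would release 19.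

Step 10. Acylation of the hindered secondary alcohol by a 2,6-disubstituted benzoyl chloride may be slow; the amine base may then cause β-elimination of the new ester and aromatisation, or epimerise C7. The fallback sets out from 22 and 19 and returns at 24. Acid 22 would be converted with 2,2′-dipyridyl disulfide and PPh3 into the 2-pyridyl thioester F3, which would acylate 19 under silver activation (AgOTf, CH2Cl2, no base), a thiophilic rather than base-mediated acyl transfer.

Step 11. Protic acid may enolise the C8 ketone and ionise the C6 ester, leading to loss of orsellinic acid and aromatisation, or hydrolyse the dienol ether. The fallback sets out from 24 and returns at 25. Non-protic silylative cleavage with TMSOTf/2,2′-bipyridyl (aryl methoxymethyl ethers) and TMSOTf/2,6-lutidine (tert-butyl ester) would give the tris(trimethylsilyl) compound F4, which a pH 7 aqueous work-up would hydrolyse to 25.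

Further compounds
F1 | step 8 | tert-butyl (5E,8R,9R)-8-(tert-butyldimethylsilyloxy)-6-methoxy-9-methyl-4,10-dioxododeca-5,11-dienoate | C=CC(=O)[C@H](C)[C@H](O[Si](C)(C)C(C)(C)C)C/C(OC)=C\C(=O)CCC(=O)OC(C)(C)C
F2 | step 8 | tert-butyl 3-[(6R,7R)-6-(tert-butyldimethylsilyloxy)-7-methyl-8-oxo-5,6,7,8-tetrahydro-1H-isochromen-3-yl]propanoate | CC(C)(C)[Si](C)(C)O[C@@H]1CC2=C(COC(CCC(=O)OC(C)(C)C)=C2)C(=O)[C@@H]1C
F3 | step 10 | S-(pyridin-2-yl) 2,4-bis(methoxymethoxy)-6-methylbenzenecarbothioate | Cc1cc(OCOC)cc(OCOC)c1C(=O)Sc1ccccn1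
F4 | step 11 | trimethylsilyl 3-[(6R,7R)-6-{2,4-bis(trimethylsilyloxy)-6-methylbenzoyloxy}-7-methyl-8-oxo-5,6,7,8-tetrahydro-1H-isochromen-3-yl]propanoate | Cc1cc(O[Si](C)(C)C)cc(O[Si](C)(C)C)c1C(=O)O[C@@H]1CC2=C(COC(CCC(=O)O[Si](C)(C)C)=C2)C(=O)[C@@H]1C
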